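If the average length (the number-average degree of polymerisation) divides monomer in chains by chains begun, what must we find for these two flasks?

| setting | south-west | east | cedar | larch |
|---|---|---|---|---|
| free monomer | 0.20 M | 0.20 M | 0.20 M | 0.20 M |
| protic impurity | 0.056 M | 0.085 M | 0.0400 M | 0.0600 M |
| initiator | 2 mol% | 2 mol% | 2 mol% | 2 mol% |
| remark | run made earlier | run made earlier |  |  |
| time |  |  | 3.0 d | 3.0 d |

| run | time / d | monomer in chains / % |
|---|---|---|
| south-west | 0.250 | 7.9 |
| south-west | 0.833 | 14.9 |
| south-west | 1.25 | 20.2 |
| south-west | 2.00 | 22.6 |
| south-west | 3.00 | 25.9 |
| east | 0.250 | 5.2 |
| east | 0.833 | 11.2 |
| east | 1.25 | 12.7 |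
| east | 2.00 | 14.4 |
| east | 3.00 | 17.1 |

(readings scatter by 1 percentage point)

- which of the two ends with the longer chains by the average number of monomer units in a chain (chains begun, living or dead) ("neither" if they lie within 10%) (cedar / larch / neither)
- average number of monomer units in a chain (chains begun, living or dead) at the end, cedar
- average number of monomer units in a chain (chains begun, living or dead) at the end, larch

- the average divides the monomer in chains by the number of chains begun, living and dead together
- the earlier runs were read with a standard deviation of 1 percentage point
- steps that have been proposed: free monomer + initiator -> living end + monomer in chains; free monomer + living end -> monomer in chains + living end; monomer in chains + living end -> free monomer + living end; living end + monomer in chains -> dead end; protic impurity + free monomer -> quenched substrate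
- the earlier runs do not show the number of chains; that part of a forecast is a guess

Two amounts, and the readings show one of them. What about the chains begun? Freeze them. In the proposed steps a chain begins when initiator reacts, and an end that dies still counts as a chain begun. So once the initiator has reacted, the chain count 0.00400 M, meaning the concentration of chains begun, is the same in cedar and larch.

Is that shown? No, it is an assumption, since the readings do not count chains.

And the monomer in chains? At the last reading, south-west holds 25.9% with 0.056 M of impurity, and east holds 17.1% with 0.085 M. I draw a straight line through these two points, with slope 3.03 L mol⁻¹. It gives larch 24.7% and cedar 30.8%.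

Where is this weakest? At cedar, whose impurity lies below that of both runs, so its value is an extrapolation.

Dividing by the chain count, my lengths are 15.4 for cedar and 12.3 for larch. Their gap of 24.6% is wider than the margin of 10%.

The forecast says cedar, with 15.7 for cedar and 12.3 for larch, reasoning that “If all the initiator starts chains, they equal 2% of the monomer charge”. For cedar it stands a little above my 15.4.

The flask gives cedar, with 15.6 for cedar and 12.3 for larch.

    free monomer + initiator → living end + monomer in chains (k = 17.0 L mol⁻¹ h⁻¹)
    free monomer + living end → monomer in chains + living end, rate k2*[living end]*[free monomer] (k = 5.10 L mol⁻¹ h⁻¹)
    monomer in chains + living end → free monomer + living end, rate k3*[living end] as long as [monomer in chains] is above zero (k = 0.380 h⁻¹)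
    living end + monomer in chains → dead end (k = 0.130 L mol⁻¹ h⁻¹)
    protic impurity + free monomer → quenched substrate (k = 1.30 L mol⁻¹ h⁻¹)

Cedar's initiator stands at 0% of its charge after 1.50 d, and dividing its 31.1% in chains after 3.00 d by the chain count gives 15.6. The gap between the flasks comes from the difference in protic impurity: with that difference taken away, larch moves from 12.3 to 15.6. On larch's recipe at 0.80 M of free monomer, the chain count is 0.0160 M, and 67.2% in chains after 3.00 d gives 33.6; the simulated average in that flask is 33.6.

(The runs come from a simulation for an exercise.)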